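**Retrosynthetic overview**

1. Numbering: C1 anisoyloxy carbinol, C2 CH2, C3 methyl-bearing sp2 carbon, C4 =CH, C5 CH2, C6 angular-methyl quaternary carbon, C7 ketone, C8 CH2, C9 isopropyl carbinol, C10 fusion CH; ring A = C1–C6 plus C10 (seven-membered), ring B = C6–C10 (five-membered); β = face of the C6 methyl group.
2. Feature: with C1 taken back to an enol ether, ring A is a cyclohepta-1,4-diene (C1=C10 and C3=C4) whose C5–C6 bond ends at the quaternary C6, which is the product pattern of a cis-divinylcyclopropane Cope rearrangement.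
3. Key disconnection: C1–C2 and C5–C6. Ring A is closed last onto ring B by cyclopropanation of a 2-silyloxybuta-1,3-diene with a ring B alkenyl(methoxy)carbene complex of Cr(CO)5, then [3,3] shift; the C3 silyloxy group steers the carbene and is exchanged for the C3 methyl group afterwards.
4. Ring B is made first from (R)-4-silyloxycyclopentenone (C6 methyl, C10 bromide, C9 isopropyl anti to the C7 silyloxy group); C1 comes from a CO ligand of Cr(CO)6.
5. After ring A: C1 enol ether to ketone with C10–H α, C9–OH-directed reduction to the 1α-alcohol, anisoylation, C7 desilylation and oxidation.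

Key step: step 8

Assumption: (R)-4-(tert-butyldimethylsilyloxy)cyclopent-2-en-1-one (1) is bought as the single enantiomer and is the source of all absolute stereochemistry. Its carbonyl carbon becomes C9, the α-carbon C10, the β-carbon C6, the silyloxy carbon C7 and the remaining CH2 C8.

Remark on the diene: isoprene is not used as the four-carbon partner. A sterically shielded chromium carbene is expected to engage its unhindered vinyl group, which would put the methyl group on C4. An enol ether double bond in the diene fixes the site of attack, and the oxygen left on C3 is exchanged for methyl in steps 9 and 10.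

Locants in the names of bicyclic compounds follow the C1–C10 numbering above, not von Baeyer numbering.

**Route**

Step 1
Reactants: 1 (R)-4-(tert-butyldimethylsilyloxy)cyclopent-2-en-1-one
Product: 2 (3R,4R)-4-(tert-butyldimethylsilyloxy)-3-methyl-1-(trimethylsilyloxy)cyclopent-1-ene (methyl trans to OTBS)
Conditions: Me2CuLi (from MeLi and CuI), Et2O, −78 °C; then TMSCl, Et3N, −78 → 0 °C
Reagents that add atoms: lithium dimethylcuprate, [Li+].C[Cu-]C; chlorotrimethylsilane, C[Si](C)(C)Cl
Why: Cuprate conjugate addition delivers the future C6 methyl group anti to the silyloxy group and the enolate is silylated cold, before it can transpose and expel the silyloxy group (conjugate addition with enolate trapping); the methyl-bearing stereocentre is erased in step 2.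

Step 2
Reactants: 2 (3R,4R)-4-(tert-butyldimethylsilyloxy)-3-methyl-1-(trimethylsilyloxy)cyclopent-1-ene
Product: 3 (R)-4-(tert-butyldimethylsilyloxy)-3-methylcyclopent-2-en-1-one
Conditions: Pd(OAc)2 (1.05 equiv), MeCN, rt
Reagents that add atoms: none
Why: Saegusa–Ito oxidation: the silyl enol ether gives a palladium enolate at C10 whose only β-hydrogen sits on the methyl-bearing carbon, so the enone double bond returns between C10 and C6 and the C7 stereocentre is untouched.

Step 3
Reactants: 3 (R)-4-(tert-butyldimethylsilyloxy)-3-methylcyclopent-2-en-1-one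
Product: 5 (R)-2-bromo-4-(tert-butyldimethylsilyloxy)-3-methylcyclopent-2-en-1-one, via dibromo ketone 4 (not isolated)
Conditions: Br2, CH2Cl2, 0 °C; then Et3N, 0 °C → rt
Reagents that add atoms: bromine, BrBr
Why: Bromine adds across the enone double bond and triethylamine removes the acidic α-hydrogen with loss of the β-bromide (bromination–dehydrobromination of an enone), which leaves bromine on C10.

Step 4
Reactants: 5 (R)-2-bromo-4-(tert-butyldimethylsilyloxy)-3-methylcyclopent-2-en-1-one; 6 isopropylmagnesium chloride
Product: 7 (1R,4R)-2-bromo-4-(tert-butyldimethylsilyloxy)-3-methyl-1-(propan-2-yl)cyclopent-2-en-1-ol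
Conditions: iPrMgCl, CeCl3, THF, −78 °C
Reagents that add atoms: none
Why: Organocerium 1,2-addition to the ketone (CeCl3 suppresses enolisation and β-hydride reduction by the branched Grignard reagent); the nucleophile enters anti to the C7 silyloxy group, so the new C9 hydroxyl is cis to the C7 oxygen and the isopropyl group trans to it.

Step 5
Reactants: 7 (1R,4R)-2-bromo-4-(tert-butyldimethylsilyloxy)-3-methyl-1-(propan-2-yl)cyclopent-2-en-1-ol
Product: 8 (3R,5R)-1-bromo-3-(tert-butyldimethylsilyloxy)-2-methyl-5-(propan-2-yl)-5-(triethylsilyloxy)cyclopent-1-ene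
Conditions: TESOTf, 2,6-lutidine, CH2Cl2, −78 → 0 °C
Reagents that add atoms: triethylsilyl trifluoromethanesulfonate, CC[Si](CC)(CC)OS(=O)(=O)C(F)(F)F
Why: Silylation of a hindered tertiary alcohol with a silyl triflate and a non-nucleophilic base masks the hydroxyl for the organolithium step with a group that can later be removed beside the C7 TBS ether.

Step 6
Reactants: 8 (3R,5R)-1-bromo-3-(tert-butyldimethylsilyloxy)-2-methyl-5-(propan-2-yl)-5-(triethylsilyloxy)cyclopent-1-ene; 9 chromium hexacarbonyl, Cr(CO)6
Product: 12 pentacarbonyl{methoxy[(3R,5R)-3-(tert-butyldimethylsilyloxy)-2-methyl-5-(propan-2-yl)-5-(triethylsilyloxy)cyclopent-1-en-1-yl]methylidene}chromium, via vinyllithium 10 (not isolated), via lithium acyl chromate 11 (not isolated)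
Conditions: t-BuLi (2.1 equiv), THF, −78 °C; Cr(CO)6, −78 °C → rt; then MeOTf, CH2Cl2, 0 °C
Reagents that add atoms: methyl trifluoromethanesulfonate, COS(=O)(=O)C(F)(F)F
Why: Fischer carbene synthesis (bromine–lithium exchange, addition of the vinyllithium to a CO ligand, O-methylation of the acyl chromate) turns a CO carbon into C1; the vinyllithium is safe because β-elimination would need a cyclic allene and the C7 silyl group lies on the far side of the ring alkene from lithium.

Step 7
Reactants: 13 but-3-en-2-one (methyl vinyl ketone)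
Product: 14 2-(tert-butyldimethylsilyloxy)buta-1,3-diene
Conditions: TBSOTf, Et3N, Et2O, 0 °C
Reagents that add atoms: tert-butyldimethylsilyl trifluoromethanesulfonate, CC(C)(C)[Si](C)(C)OS(=O)(=O)C(F)(F)F
Why: Soft enolisation and O-silylation of the methyl ketone (silyl dienol ether formation) gives a diene whose enol ether double bond is its most nucleophilic site.

Step 8
Reactants: 12 ring B alkenyl(methoxy)carbene complex of Cr(CO)5; 14 2-(tert-butyldimethylsilyloxy)buta-1,3-diene
Product: 16 1-methoxy-6β-methyl-9α-isopropyl-3,7β-bis(tert-butyldimethylsilyloxy)-9β-(triethylsilyloxy)bicyclo[5.3.0]deca-1(10),3-diene, via cis-divinylcyclopropane 15 (not isolated)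
Conditions: 14 (5 equiv), PhMe, 80 °C then 110 °C, sealed tube, Ar
Reagents that add atoms: none
Why: Thermal loss of CO from 12 frees a site on chromium, the silyl enol ether double bond of 14 is cyclopropanated at the carbene carbon through a chromacyclobutane and reductive elimination, and the cis-1-alkenyl-2-vinylcyclopropane 15 undergoes a boat [3,3] (divinylcyclopropane to cycloheptadiene) rearrangement; the closest known reaction type is the formal (4+3) cycloaddition of alkenyl(alkoxy)carbene complexes of Cr(CO)5 with 2-silyloxy- and 2-amino-1,3-dienes. Ring A is closed by C5–C6 bond formation in the Cope step (C1–C2 having been made in the cyclopropanation), a four-carbon enlargement of the cyclopropane in which the vicinal OMe/OTBS donor pair weakens the C1–C3 bond that breaks. The only new stereocentre, quaternary C6, is set by the face of the C10=C6 alkene that C5 reaches, and the OTBS group on the neighbouring C7 directs bonding to the opposite (α) face, so the methyl group ends β, cis to the C9 oxygen. The regiochemistry (C3 oxygen next to C2) needs attack on the oxygenated double bond, which the silyloxy group secures electronically, while the fully substituted C6 terminus shuts off the competing Diels–Alder reaction of the alkenyl carbene. The trans cyclopropane and the cis epimer leading to the β-face product are expected to interconvert with 15 at the reaction temperature by reversible homolysis of the donor-flanked C1–C3 bond, so material should funnel through the less hindered Cope transition state. The weak point is the methyl group on C6, which points into the boat and slows the rearrangement, hence the final heating to 110 °C.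

Step 9
Reactants: 16 1-methoxy-6β-methyl-9α-isopropyl-3,7β-bis(tert-butyldimethylsilyloxy)-9β-(triethylsilyloxy)bicyclo[5.3.0]deca-1(10),3-diene
Product: 18 1-methoxy-6β-methyl-9α-isopropyl-7β-(tert-butyldimethylsilyloxy)-9β-(triethylsilyloxy)bicyclo[5.3.0]deca-1(10),3-dien-3-yl trifluoromethanesulfonate, via cesium enolate 17 (not isolated)
Conditions: CsF, PhNTf2, DME, rt
Reagents that add atoms: N-phenylbis(trifluoromethanesulfonimide), O=S(=O)(N(c1ccccc1)S(=O)(=O)C(F)(F)F)C(F)(F)F
Why: Fluoride cleaves the silyl enol ether much faster than the hindered alkyl silyl ethers at C7 and C9, and the cesium enolate is triflated on oxygen as it forms, so the C3=C4 position fixed by the Cope step is carried into the triflate (silyl enol ether to enol triflate exchange).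

Step 10
Reactants: 18 C3 enol triflate
Product: 19 1-methoxy-3,6β-dimethyl-9α-isopropyl-7β-(tert-butyldimethylsilyloxy)-9β-(triethylsilyloxy)bicyclo[5.3.0]deca-1(10),3-diene
Conditions: MeMgBr, Fe(acac)3 (5 mol %), THF–NMP, −30 °C
Reagents that add atoms: methylmagnesium bromide, C[Mg]Br
Why: Iron-catalysed Kumada-type cross-coupling of the alkenyl triflate with the methyl Grignard reagent puts the methyl group on C3 without moving the alkene; the enol ether and silyl ethers are inert at this temperature.

Step 11
Reactants: 19 C1 methyl enol ether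
Product: 20 3,6β-dimethyl-9α-isopropyl-7β-(tert-butyldimethylsilyloxy)-9β-(triethylsilyloxy)-10α-H-bicyclo[5.3.0]dec-3-en-1-one (trans-fused)
Conditions: (CO2H)2, THF–H2O, 0 °C → rt
Reagents that add atoms: water, O
Why: Enol ether hydrolysis by rate-limiting C-protonation at C10 and collapse of the hemiketal; the proton should enter from the α face, away from the C6 methyl and C9 silyloxy groups, to give the trans fusion (also the arrangement that keeps the C10–C1 bond anti to the isopropyl group), and a weak carboxylic acid is chosen because this general-acid-catalysed path does not depend on ionising the allylic C9–O bond.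

Step 12
Reactants: 20 trans-fused C1 ketone
Product: 21 9β-hydroxy-3,6β-dimethyl-9α-isopropyl-7β-(tert-butyldimethylsilyloxy)-10α-H-bicyclo[5.3.0]dec-3-en-1-one
Conditions: HF·pyridine, pyridine, THF, 0 °C
Reagents that add atoms: none
Why: Selective desilylation: HF cleaves the triethylsilyl ether far faster than the neopentyl-type secondary TBS ether at C7, and the pyridine buffer protects the β-hydroxy ketone and the β,γ-alkene from acid.

Step 13
Reactants: 21 9β-hydroxy C1 ketone
Product: 22 3,6β-dimethyl-9α-isopropyl-7β-(tert-butyldimethylsilyloxy)-10α-H-bicyclo[5.3.0]dec-3-ene-1α,9β-diol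
Conditions: Me4NBH(OAc)3, AcOH–MeCN, −30 → 0 °C
Reagents that add atoms: none
Why: Evans–Saksena directed reduction: the C9 hydroxyl exchanges onto boron and hydride is delivered within the molecule to the β face of the C1 ketone, so the new hydroxyl is α, trans to the C9 hydroxyl, as the target requires.

Step 14
Reactants: 22 1α,9β-diol; 23 4-methoxybenzoyl chloride
Product: 24 9β-hydroxy-3,6β-dimethyl-9α-isopropyl-7β-(tert-butyldimethylsilyloxy)-10α-H-bicyclo[5.3.0]dec-3-en-1α-yl 4-methoxybenzoate
Conditions: 4-MeOC6H4COCl, Et3N, DMAP (cat.), CH2Cl2, 0 °C → rt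
Reagents that add atoms: none
Why: DMAP-catalysed acylation takes the secondary C1 hydroxyl, while the tertiary C9 hydroxyl, flanked by the isopropyl group and the ring fusion, does not react.

Step 15
Reactants: 24 C7 silyl ether of the anisate
Product: 25 7β,9β-dihydroxy-3,6β-dimethyl-9α-isopropyl-10α-H-bicyclo[5.3.0]dec-3-en-1α-yl 4-methoxybenzoate
Conditions: HF·pyridine, THF, rt
Reagents that add atoms: none
Why: Fluoride-driven desilylation of the C7 TBS ether under non-basic conditions avoids acyl migration and ester cleavage.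

Step 16
Reactants: 25 7β,9β-diol anisate
Product: 26 target, 9β-hydroxy-3,6β-dimethyl-7-oxo-9α-isopropyl-10α-H-bicyclo[5.3.0]dec-3-en-1α-yl 4-methoxybenzoate
Conditions: Dess–Martin periodinane, pyridine, CH2Cl2, 0 °C → rt
Reagents that add atoms: none
Why: Dess–Martin oxidation of the only secondary alcohol gives the C7 ketone; C6 is quaternary, so no stereocentre next to the new ketone can epimerise, and the tertiary alcohol is inert.

**Compound list**

1 | (R)-4-(tert-butyldimethylsilyloxy)cyclopent-2-en-1-one | O=C1C=C[C@H](O[Si](C)(C)C(C)(C)C)C1 | starting material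
2 | (3R,4R)-4-(tert-butyldimethylsilyloxy)-3-methyl-1-(trimethylsilyloxy)cyclopent-1-ene | C[Si](C)(C)OC1=C[C@@H](C)[C@H](O[Si](C)(C)C(C)(C)C)C1 | intermediate
3 | (R)-4-(tert-butyldimethylsilyloxy)-3-methylcyclopent-2-en-1-one | O=C1C=C(C)[C@H](O[Si](C)(C)C(C)(C)C)C1 | intermediate
4 | 2,3-dibromo-4-(tert-butyldimethylsilyloxy)-3-methylcyclopentan-1-one (bromide epimers, not isolated) | O=C1C(Br)C(C)(Br)[C@H](O[Si](C)(C)C(C)(C)C)C1 | intermediate
5 | (R)-2-bromo-4-(tert-butyldimethylsilyloxy)-3-methylcyclopent-2-en-1-one | O=C1C(Br)=C(C)[C@H](O[Si](C)(C)C(C)(C)C)C1 | intermediate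
6 | isopropylmagnesium chloride | CC(C)[Mg]Cl | starting material
7 | (1R,4R)-2-bromo-4-(tert-butyldimethylsilyloxy)-3-methyl-1-(propan-2-yl)cyclopent-2-en-1-ol | BrC1=C(C)[C@H](O[Si](C)(C)C(C)(C)C)C[C@@]1(O)C(C)C | intermediate
8 | (3R,5R)-1-bromo-3-(tert-butyldimethylsilyloxy)-2-methyl-5-(propan-2-yl)-5-(triethylsilyloxy)cyclopent-1-ene | BrC1=C(C)[C@H](O[Si](C)(C)C(C)(C)C)C[C@@]1(O[Si](CC)(CC)CC)C(C)C | intermediate
9 | chromium hexacarbonyl, Cr(CO)6 | O=C=[Cr](=C=O)(=C=O)(=C=O)(=C=O)=C=O | starting material
10 | ring B vinyllithium (lithium in place of bromine in 8, not isolated) | [Li]C1=C(C)[C@H](O[Si](C)(C)C(C)(C)C)C[C@@]1(O[Si](CC)(CC)CC)C(C)C | intermediate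
11 | lithium pentacarbonyl(ring B acyl)chromate (not isolated) | [Li+].[O-]C(=[Cr](=C=O)(=C=O)(=C=O)(=C=O)=C=O)C1=C(C)[C@H](O[Si](C)(C)C(C)(C)C)C[C@@]1(O[Si](CC)(CC)CC)C(C)C | intermediate
12 | pentacarbonyl{methoxy[(3R,5R)-3-(tert-butyldimethylsilyloxy)-2-methyl-5-(propan-2-yl)-5-(triethylsilyloxy)cyclopent-1-en-1-yl]methylidene}chromium | COC(=[Cr](=C=O)(=C=O)(=C=O)(=C=O)=C=O)C1=C(C)[C@H](O[Si](C)(C)C(C)(C)C)C[C@@]1(O[Si](CC)(CC)CC)C(C)C | intermediate
13 | but-3-en-2-one | CC(=O)C=C | starting material
14 | 2-(tert-butyldimethylsilyloxy)buta-1,3-diene | C=CC(=C)O[Si](C)(C)C(C)(C)C | intermediate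
15 | 1-methoxy-1-(ring B cyclopentenyl)-2-(tert-butyldimethylsilyloxy)-2-vinylcyclopropane, alkenyl and vinyl groups cis (not isolated) | CO[C@]1(C[C@]1(O[Si](C)(C)C(C)(C)C)C=C)C2=C(C)[C@H](O[Si](C)(C)C(C)(C)C)C[C@@]2(O[Si](CC)(CC)CC)C(C)C | intermediate
16 | 1-methoxy-6β-methyl-9α-isopropyl-3,7β-bis(tert-butyldimethylsilyloxy)-9β-(triethylsilyloxy)bicyclo[5.3.0]deca-1(10),3-diene | COC1=C2[C@](O[Si](CC)(CC)CC)(C(C)C)C[C@@H](O[Si](C)(C)C(C)(C)C)[C@]2(C)CC=C(O[Si](C)(C)C(C)(C)C)C1 | intermediate
17 | cesium C3 enolate of the C3=C4 enol (not isolated) | COC1=C2[C@](O[Si](CC)(CC)CC)(C(C)C)C[C@@H](O[Si](C)(C)C(C)(C)C)[C@]2(C)CC=C([O-])C1.[Cs+] | intermediate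
18 | C3 enol triflate (C3=C4), C1 methyl enol ether | COC1=C2[C@](O[Si](CC)(CC)CC)(C(C)C)C[C@@H](O[Si](C)(C)C(C)(C)C)[C@]2(C)CC=C(OS(=O)(=O)C(F)(F)F)C1 | intermediate
19 | 1-methoxy-3,6β-dimethyl-9α-isopropyl-7β-(tert-butyldimethylsilyloxy)-9β-(triethylsilyloxy)bicyclo[5.3.0]deca-1(10),3-diene | COC1=C2[C@](O[Si](CC)(CC)CC)(C(C)C)C[C@@H](O[Si](C)(C)C(C)(C)C)[C@]2(C)CC=C(C)C1 | intermediate
20 | trans-fused C1 ketone, 7β-OTBS, 9β-OTES, 10α-H | O=C1CC(C)=CC[C@@]2(C)[C@H](O[Si](C)(C)C(C)(C)C)C[C@@](O[Si](CC)(CC)CC)(C(C)C)[C@H]12 | intermediate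
21 | 9β-hydroxy C1 ketone, 7β-OTBS | O=C1CC(C)=CC[C@@]2(C)[C@H](O[Si](C)(C)C(C)(C)C)C[C@@](O)(C(C)C)[C@H]12 | intermediate
22 | 1α,9β-diol, 7β-OTBS | O[C@H]1CC(C)=CC[C@@]2(C)[C@H](O[Si](C)(C)C(C)(C)C)C[C@@](O)(C(C)C)[C@H]12 | intermediate
23 | 4-methoxybenzoyl chloride | COc1ccc(C(=O)Cl)cc1 | starting material
24 | 1α-(4-methoxybenzoate), 9β-ol, 7β-OTBS | COc1ccc(C(=O)O[C@H]2CC(C)=CC[C@@]3(C)[C@H](O[Si](C)(C)C(C)(C)C)C[C@@](O)(C(C)C)[C@H]23)cc1 | intermediate
25 | 1α-(4-methoxybenzoate), 7β,9β-diol | COc1ccc(C(=O)O[C@H]2CC(C)=CC[C@@]3(C)[C@H](O)C[C@@](O)(C(C)C)[C@H]23)cc1 | intermediate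
26 | CNP0232277.1 | COc1ccc(C(=O)O[C@H]2CC(C)=CC[C@@]3(C)C(=O)C[C@@](O)(C(C)C)[C@H]23)cc1 | target

**Step count**

Total: 16 steps. Longest linear sequence: 15 steps (steps 1–6 and 8–16, from 1 to 26); step 7 is a one-step side branch.

**Steps most likely to fail**

1. Step 8. The carbene carbon is shielded by the C9 quaternary centre and the C6 methyl group, so thermal decomposition of the complex may overtake cyclopropanation; the Cope step may also run partly through the β-face boat (poor facial selectivity at C6). The fallback closes ring A by ring-closing metathesis instead of cycloaddition. It sets out from bromide 8: bromine–lithium exchange as in step 6 and addition to 3-methylbut-3-enal should give the dienyl carbinol F1, and Dess–Martin oxidation the methallyl enone F2. Copper-mediated conjugate addition of allylmagnesium bromide (CuBr·SMe2, TMSCl, THF, −78 °C), anti to the C7 silyloxy group, with protonation at C10 on work-up, should give the 6α-allyl ketone F3. Ring-closing metathesis with the second-generation Grubbs catalyst then joins C3 to C4 and comes back to the route at ketone 20.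

2. Step 11. Three processes threaten it: acid-promoted ionisation of the C9 silyloxy group through the enol ether (loss of the tertiary oxygen), protonation of C10 from the β face (cis fusion), and migration of the C3=C4 alkene into conjugation once the ketone exists. The fallback avoids Brønsted acid and sets out from enol ether 19. N-bromosuccinimide in NaHCO3-buffered aqueous THF at −20 °C should convert the enol ether, by bromonium attack at C10 and hydration at C1, into the C10-bromo ketone F4. Radical debromination with Bu3SnH and AIBN in benzene then returns to ketone 20.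

3. Step 13. Exchange of the hindered tertiary C9 hydroxyl onto boron may be slow, so undirected hydride attack with poor facial selectivity at C1 could take over. The fallback tethers the hydride and sets out from hydroxy ketone 21. Chlorodi(propan-2-yl)silane with imidazole and DMAP should give the C9 di(propan-2-yl)silyl ether F5. SnCl4-catalysed intramolecular hydrosilylation (CH2Cl2, −78 °C) delivers hydride to the β face of C1 and should give the cyclic C1,C9 silylene F6. HF·pyridine at 0 °C opens the silylene and comes back to the route at diol 22.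

**Further compounds**

F1 | step 8 | dienyl carbinol, 1-(ring B cyclopentenyl)-3-methylbut-3-en-1-ol (carbinol epimers) | C=C(C)CC(O)C1=C(C)[C@H](O[Si](C)(C)C(C)(C)C)C[C@@]1(O[Si](CC)(CC)CC)C(C)C
F2 | step 8 | methallyl enone, 1-(ring B cyclopentenyl)-3-methylbut-3-en-1-one | C=C(C)CC(=O)C1=C(C)[C@H](O[Si](C)(C)C(C)(C)C)C[C@@]1(O[Si](CC)(CC)CC)C(C)C
F3 | step 8 | 6α-allyl ketone, 6β-methyl, 10α-H | C=C(C)CC(=O)[C@@H]1[C@@](C)(CC=C)[C@H](O[Si](C)(C)C(C)(C)C)C[C@@]1(O[Si](CC)(CC)CC)C(C)C
F4 | step 11 | C10-bromo ketone (C10 configuration open) | O=C1CC(C)=CC[C@@]2(C)[C@H](O[Si](C)(C)C(C)(C)C)C[C@@](O[Si](CC)(CC)CC)(C(C)C)C12Br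
F5 | step 13 | C9 di(propan-2-yl)silyl ether of 21 | O=C1CC(C)=CC[C@@]2(C)[C@H](O[Si](C)(C)C(C)(C)C)C[C@@](O[SiH](C(C)C)C(C)C)(C(C)C)[C@H]12
F6 | step 13 | cyclic C1,C9 di(propan-2-yl)silylene of 22 | CC(C)[Si]1(C(C)C)O[C@H]2CC(C)=CC[C@@]3(C)[C@H](O[Si](C)(C)C(C)(C)C)C[C@@](O1)(C(C)C)[C@H]23
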